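**Plan**

1. Numbering and feature: the core is numbered as 1,6,7,11b-tetrahydrobenzo[6,7]cyclohepta[1,2,3-cd]benzofuran (ring A = central arene, ring B = the 2,4-dihydroxyphenyl group on C-7, ring C = the resorcinol ring of the seven-membered ring E, D2 = the core furan, D1 = the second furan on O-4/C-5). C-7 (H, ring B), its neighbour C-6 (H2) and the ortho hydroxyl of ring B together are a ring-opened 2,3-diaryl-2,3-dihydrobenzofuran, so this oxygen can hold C-6 as a benzyl ether and be released again by hydrogenolysis.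
2. Retrosynthesis (eight phenols as methyl ethers): D1 is cut at its C-3–C-5 bond (carbene insertion into a 4-methoxybenzyl ether C–H); D2 at C-11b–C-1 and C-1–O ([4+1] of a ring-E ortho-quinone methide with a sulfur ylide); ring E at the C-11b–ring A bond (Friedel–Crafts acylation); then, with the O–C-6 bond put back, the C-6–C-7 bond (carbene C–H insertion).
3. Forward order: benzyl aryl ether, diaryl ketone, diazo compound, temporary cis-dihydrobenzofuran (C-6–C-7 bond), carboxyl for bromine, hydrogenolysis of O–C-6, ring E, furan D2, furan D1, global demethylation.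
4. Stereochemistry: C-7 from Rh2(S-PTAD)4 in the insertion; C-11b and C-1 from ylide attack on the ortho-quinone methide anti to the pseudo-axial ring B, followed by trans ring closure; C-3 of D1 from Rh2(R-PTAD)4 and C-2 of D1 by acid equilibration to trans.

Key step: step 7

Assumption: Rh2(S-PTAD)4 is taken to give the 3R centre of 11; step 21 needs the opposite spatial sense at the carbene carbon and therefore uses Rh2(R-PTAD)4; should the sense of induction be the reverse, the two antipodes are exchanged.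

**Route**

Step 1
Reactants: 1 3,5-dihydroxybenzyl alcohol
Product: 2 3,5-diisopropoxybenzyl alcohol
Conditions: i-PrBr, K2CO3, DMF, 60 °C
Reagents that add atoms: 2-bromopropane CC(C)Br
Why: Williamson etherification alkylates the two phenoxides and leaves the far less acidic benzylic alcohol free, and isopropyl aryl ethers can later be cleaved with BCl3 beside methyl ethers.

Step 2
Reactants: 2 3,5-diisopropoxybenzyl alcohol; 3 2-bromo-5-methoxyphenol
Product: 4 1-bromo-2-[(3,5-diisopropoxybenzyl)oxy]-4-methoxybenzene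
Conditions: PPh3, DIAD, THF, 0 → 25 °C
Reagents that add atoms: none
Why: Mitsunobu etherification of a primary benzylic alcohol with an acidic phenol installs the benzyl ether whose OCH2 is the future C-6 and whose oxygen is the future ortho hydroxyl of ring B.

Step 3
Reactants: 4 1-bromo-2-[(3,5-diisopropoxybenzyl)oxy]-4-methoxybenzene; 5 2-bromo-4,6-dimethoxybenzaldehyde
Product: 7 (2-bromo-4,6-dimethoxyphenyl){2-[(3,5-diisopropoxybenzyl)oxy]-4-methoxyphenyl}methanol (racemic), via aryllithium 6 (not isolated)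
Conditions: n-BuLi, THF, −78 °C; then 5, −78 → 0 °C; H2O
Reagents that add atoms: none
Why: Bromine–lithium exchange at −78 °C is faster than deprotonation of the benzylic ether, and 1,2-addition of the aryllithium to the aldehyde outruns exchange with the bromide of 5; the carbinol centre is removed in step 4.

Step 4
Reactants: 7 (2-bromo-4,6-dimethoxyphenyl){2-[(3,5-diisopropoxybenzyl)oxy]-4-methoxyphenyl}methanol
Product: 8 (2-bromo-4,6-dimethoxyphenyl){2-[(3,5-diisopropoxybenzyl)oxy]-4-methoxyphenyl}methanone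
Conditions: Dess–Martin periodinane, CH2Cl2, 25 °C
Reagents that add atoms: none
Why: Dess–Martin oxidation converts the hindered benzhydrol into the diaryl ketone under neutral conditions that spare the benzyl ether and the aryl bromide.

Step 5
Reactants: 8 (2-bromo-4,6-dimethoxyphenyl){2-[(3,5-diisopropoxybenzyl)oxy]-4-methoxyphenyl}methanone
Product: 9 hydrazone of ketone 8 (C=N–NH2; E/Z mixture)
Conditions: N2H4·H2O (excess), AcOH (cat.), EtOH, 100 °C (sealed tube)
Reagents that add atoms: hydrazine (as hydrate) NN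
Why: Acid-catalysed hydrazone formation; the three ortho substituents that make forcing conditions necessary also block azine formation.

Step 6
Reactants: 9 hydrazone of ketone 8
Product: 10 1-bromo-2-(diazo{2-[(3,5-diisopropoxybenzyl)oxy]-4-methoxyphenyl}methyl)-3,5-dimethoxybenzene
Conditions: MnO2, CH2Cl2, 0 → 25 °C; filtration through Celite, solution used at once
Reagents that add atoms: none
Why: MnO2 dehydrogenation of an N-unsubstituted diaryl ketone hydrazone is the standard route to diaryldiazomethanes and touches neither the ethers nor the aryl bromide.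

Step 7
Reactants: 10 1-bromo-2-(diazo{2-[(3,5-diisopropoxybenzyl)oxy]-4-methoxyphenyl}methyl)-3,5-dimethoxybenzene
Product: 11 (2R,3R)-3-(2-bromo-4,6-dimethoxyphenyl)-2-(3,5-diisopropoxyphenyl)-6-methoxy-2,3-dihydrobenzofuran (2,3-cis)
Conditions: Rh2(S-PTAD)4 (1 mol %), CH2Cl2, 0 → 25 °C
Reagents that add atoms: none
Why: Rh2(S-PTAD)4 takes N2 from 10 to give a donor/donor rhodium carbene, which inserts in a concerted, hydride-transfer-like manner into the benzylic ether C–H lying 1,5 to the carbene carbon and so forms the future C-6–C-7 bond. The closest known reaction type is the enantioselective intramolecular C–H insertion of diaryl carbenes into benzyl ethers with Rh2(PTAD)4 catalysts, which gives cis-2,3-diaryl-2,3-dihydrobenzofurans. The temporary dihydrofuran closes by C-2–C-3 bond formation through a five-centre transition state (1,5-insertion), the ring oxygen being already in place. C-3 (the later C-7) is set by the chiral carboxylate ligands, which differentiate the two faces of the carbene, and C-2 follows as cis from the geometry of the concerted insertion; C-2 is erased in step 9, so only the catalyst-controlled centre counts. The step needs insertion at the benzylic OCH2 and not at the ortho OCH3 of the bromoaryl ring or at the isopropyl methines; the OCH2 hydrogen is activated by both oxygen and an electron-rich aryl group, whereas the methoxy C–H is primary and the isopropyl groups are out of reach. The aryl bromide and all ethers are spectators, and the low electrophilicity of a donor/donor carbene disfavours azine and dimer formation.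

Step 8
Reactants: 11 (2R,3R)-3-(2-bromo-4,6-dimethoxyphenyl)-2-(3,5-diisopropoxyphenyl)-6-methoxy-2,3-dihydrobenzofuran
Product: 13 2-[(2R,3R)-2-(3,5-diisopropoxyphenyl)-6-methoxy-2,3-dihydrobenzofuran-3-yl]-3,5-dimethoxybenzoic acid, via aryllithium 12 (not isolated)
Conditions: n-BuLi, THF, −78 °C; CO2; aq. HCl
Reagents that add atoms: carbon dioxide O=C=O
Why: Bromine–lithium exchange is faster than deprotonation of the benzylic C-3–H, and carboxylation of the aryllithium gives an acyl precursor that survives hydrogenolysis, which the bromide would not.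

Step 9
Reactants: 13 2-[(2R,3R)-2-(3,5-diisopropoxyphenyl)-6-methoxy-2,3-dihydrobenzofuran-3-yl]-3,5-dimethoxybenzoic acid
Product: 14 2-[(1R)-2-(3,5-diisopropoxyphenyl)-1-(2-hydroxy-4-methoxyphenyl)ethyl]-3,5-dimethoxybenzoic acid
Conditions: H2 (3 atm), 10% Pd/C, EtOAc–AcOH, 40 °C
Reagents that add atoms: none
Why: Hydrogenolysis of the benzylic C–O bond of a 2-aryl-2,3-dihydrobenzofuran (the pterocarpan-to-isoflavan type of cleavage) turns C-2 into the C-6 methylene and frees the ortho hydroxyl of ring B, while the diarylmethine C-7 is not touched and keeps its configuration.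

Step 10
Reactants: 14 2-[(1R)-2-(3,5-diisopropoxyphenyl)-1-(2-hydroxy-4-methoxyphenyl)ethyl]-3,5-dimethoxybenzoic acid
Product: 16 2-[(1R)-2-(3,5-diisopropoxyphenyl)-1-(2,4-dimethoxyphenyl)ethyl]-3,5-dimethoxybenzoic acid, via methyl ester 15 (not isolated)
Conditions: MeI, K2CO3, DMF, 25 °C; then LiOH, MeOH–H2O, 60 °C; aq. HCl
Reagents that add atoms: iodomethane CI
Why: Williamson methylation caps the freed phenol (and transiently the acid), and saponification of the ester returns the acid needed for the acylation.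

Step 11
Reactants: 16 2-[(1R)-2-(3,5-diisopropoxyphenyl)-1-(2,4-dimethoxyphenyl)ethyl]-3,5-dimethoxybenzoic acid
Product: 18 (10R)-10-(2,4-dimethoxyphenyl)-2,4-diisopropoxy-7,9-dimethoxy-10,11-dihydro-5H-dibenzo[a,d][7]annulen-5-one, via mixed trifluoroacetic anhydride 17 (not isolated)
Conditions: TFAA, CH2Cl2, 0 → 25 °C
Reagents that add atoms: none
Why: Intramolecular Friedel–Crafts acylation closes ring E as a dibenzosuberone at the ring-A carbon ortho and para to the two alkoxy groups; the two such carbons are equivalent, and the only ring-B carbon within reach is meta to both of its methoxy groups.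

Step 12
Reactants: 18 (10R)-10-(2,4-dimethoxyphenyl)-2,4-diisopropoxy-7,9-dimethoxy-10,11-dihydro-5H-dibenzo[a,d][7]annulen-5-one
Product: 19 (10R)-10-(2,4-dimethoxyphenyl)-4-hydroxy-2-isopropoxy-7,9-dimethoxy-10,11-dihydro-5H-dibenzo[a,d][7]annulen-5-one
Conditions: BCl3 (1.1 equiv), CH2Cl2, −78 °C; H2O
Reagents that add atoms: none
Why: Chelation-directed ether cleavage: BCl3 held between the ketone and the peri ether oxygen removes only that isopropyl group, leaving the methyl ethers and the remote isopropyl ether.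

Step 13
Reactants: 19 (10R)-10-(2,4-dimethoxyphenyl)-4-hydroxy-2-isopropoxy-7,9-dimethoxy-10,11-dihydro-5H-dibenzo[a,d][7]annulen-5-one
Product: 20 (10R)-10-(2,4-dimethoxyphenyl)-2-isopropoxy-7,9-dimethoxy-10,11-dihydro-5H-dibenzo[a,d][7]annulene-4,5-diol (C-5 epimers)
Conditions: NaBH4, THF–MeOH, 0 °C
Reagents that add atoms: none
Why: Borohydride reduction of a 2-hydroxy diaryl ketone gives the ortho-hydroxybenzhydrol, the usual ortho-quinone methide precursor; the new carbinol centre is lost in step 14, and the crude diol is used directly.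

Step 14
Reactants: 20 (10R)-10-(2,4-dimethoxyphenyl)-2-isopropoxy-7,9-dimethoxy-10,11-dihydro-5H-dibenzo[a,d][7]annulene-4,5-diol
Product: 22 (1R,7R,11bR)-7-(2,4-dimethoxyphenyl)-4-isopropoxy-8,10-dimethoxy-1-(4-methoxyphenyl)-1,6,7,11b-tetrahydrobenzo[6,7]cyclohepta[1,2,3-cd]benzofuran, via ortho-quinone methide 21 (not isolated)
Conditions: (4-MeOC6H4CH2)SMe2 BF4, Cs2CO3, MeCN, 0 → 40 °C
Reagents that add atoms: (4-methoxybenzyl)dimethylsulfonium tetrafluoroborate COc1ccc(C[S+](C)C)cc1.F[B-](F)(F)F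
Why: In this sulfur-ylide [4+1] annulation of an ortho-quinone methide, base dehydrates 20 to 21 and converts the salt into its ylide, which adds to the methide carbon (C-5 of 21, the future C-11b) on the face opposite ring B, held pseudo-axial on the neighbouring methine by allylic strain with the peri methoxy group, so that H-11b ends cis to ring B, and anti SN2 closure by the phenoxide with loss of Me2S sets C-1 trans to C-11b.

Step 15
Reactants: 22 (1R,7R,11bR)-7-(2,4-dimethoxyphenyl)-4-isopropoxy-8,10-dimethoxy-1-(4-methoxyphenyl)-1,6,7,11b-tetrahydrobenzo[6,7]cyclohepta[1,2,3-cd]benzofuran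
Product: 23 (1R,7R,11bR)-7-(2,4-dimethoxyphenyl)-8,10-dimethoxy-1-(4-methoxyphenyl)-1,6,7,11b-tetrahydrobenzo[6,7]cyclohepta[1,2,3-cd]benzofuran-4-ol
Conditions: BCl3 (3 equiv), CH2Cl2, −78 → 0 °C; H2O
Reagents that add atoms: none
Why: Lewis-acid dealkylation removes the secondary isopropyl ether selectively beside aryl methyl ethers, and the trans-dihydrofuran, being the thermodynamic isomer, is unchanged by any reversible opening of its benzylic C–O bond.

Step 16
Reactants: 23 (1R,7R,11bR)-7-(2,4-dimethoxyphenyl)-8,10-dimethoxy-1-(4-methoxyphenyl)-1,6,7,11b-tetrahydrobenzo[6,7]cyclohepta[1,2,3-cd]benzofuran-4-ol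
Product: 24 (1R,7R,11bR)-7-(2,4-dimethoxyphenyl)-4-hydroxy-8,10-dimethoxy-1-(4-methoxyphenyl)-1,6,7,11b-tetrahydrobenzo[6,7]cyclohepta[1,2,3-cd]benzofuran-5-carbaldehyde
Conditions: MgCl2, Et3N, (CH2O)n, MeCN, 80 °C; aq. HCl
Reagents that add atoms: paraformaldehyde (as formaldehyde) C=O
Why: Casnati–Skattebøl ortho-formylation acts only on the ring that carries the magnesium phenoxide, and C-5 should be preferred over C-3 as in 6-hydroxy-2,3-dihydrobenzofurans, which react para to the ring oxygen.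

Step 17
Reactants: 24 (1R,7R,11bR)-7-(2,4-dimethoxyphenyl)-4-hydroxy-8,10-dimethoxy-1-(4-methoxyphenyl)-1,6,7,11b-tetrahydrobenzo[6,7]cyclohepta[1,2,3-cd]benzofuran-5-carbaldehyde
Product: 25 (1R,7R,11bR)-7-(2,4-dimethoxyphenyl)-8,10-dimethoxy-4-[(4-methoxybenzyl)oxy]-1-(4-methoxyphenyl)-1,6,7,11b-tetrahydrobenzo[6,7]cyclohepta[1,2,3-cd]benzofuran-5-carbaldehyde
Conditions: 4-MeOC6H4CH2Cl, K2CO3, DMF, 50 °C
Reagents that add atoms: 4-methoxybenzyl chloride COc1ccc(CCl)cc1
Why: Williamson etherification of the salicylaldehyde phenol installs the benzyl ether whose OCH2 becomes C-2 of furan D1 and prevents quinone methide formation in step 18.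

Step 18
Reactants: 25 (1R,7R,11bR)-7-(2,4-dimethoxyphenyl)-8,10-dimethoxy-4-[(4-methoxybenzyl)oxy]-1-(4-methoxyphenyl)-1,6,7,11b-tetrahydrobenzo[6,7]cyclohepta[1,2,3-cd]benzofuran-5-carbaldehyde
Product: 26 (3,5-dimethoxyphenyl){(1R,7R,11bR)-7-(2,4-dimethoxyphenyl)-8,10-dimethoxy-4-[(4-methoxybenzyl)oxy]-1-(4-methoxyphenyl)-1,6,7,11b-tetrahydrobenzo[6,7]cyclohepta[1,2,3-cd]benzofuran-5-yl}methanol (carbinol epimers)
Conditions: 3,5-(MeO)2C6H3MgBr, THF, 0 °C; H2O
Reagents that add atoms: 3,5-dimethoxyphenylmagnesium bromide COc1cc([Mg]Br)cc(OC)c1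
Why: Grignard 1,2-addition to the aryl aldehyde brings in the 3-aryl group of furan D1; the carbinol centre is oxidised away in step 19.

Step 19
Reactants: 26 (3,5-dimethoxyphenyl){(1R,7R,11bR)-7-(2,4-dimethoxyphenyl)-8,10-dimethoxy-4-[(4-methoxybenzyl)oxy]-1-(4-methoxyphenyl)-1,6,7,11b-tetrahydrobenzo[6,7]cyclohepta[1,2,3-cd]benzofuran-5-yl}methanol
Product: 27 (3,5-dimethoxyphenyl){(1R,7R,11bR)-7-(2,4-dimethoxyphenyl)-8,10-dimethoxy-4-[(4-methoxybenzyl)oxy]-1-(4-methoxyphenyl)-1,6,7,11b-tetrahydrobenzo[6,7]cyclohepta[1,2,3-cd]benzofuran-5-yl}methanone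
Conditions: Dess–Martin periodinane, CH2Cl2, 25 °C
Reagents that add atoms: none
Why: Dess–Martin oxidation of the benzhydrol gives the diaryl ketone under neutral conditions tolerated by the benzyl ether and the dihydrofuran.

Step 20
Reactants: 27 (3,5-dimethoxyphenyl){(1R,7R,11bR)-7-(2,4-dimethoxyphenyl)-8,10-dimethoxy-4-[(4-methoxybenzyl)oxy]-1-(4-methoxyphenyl)-1,6,7,11b-tetrahydrobenzo[6,7]cyclohepta[1,2,3-cd]benzofuran-5-yl}methanone
Product: 28 hydrazone of ketone 27 (C=N–NH2; E/Z mixture)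
Conditions: N2H4·H2O (excess), AcOH (cat.), EtOH, 100 °C (sealed tube)
Reagents that add atoms: hydrazine (as hydrate) NN
Why: Acid-catalysed hydrazone formation as in step 5, here on a ketone with two ortho substituents.

Step 21
Reactants: 28 hydrazone of ketone 27
Product: 30 C-2(D1) epimer of 31 [core (1R,7R,11bR); furan D1 (2S,3R)-cis], via diaryldiazomethane 29 (not isolated)
Conditions: MnO2, CH2Cl2, 0 → 25 °C, filtration; Rh2(R-PTAD)4 (1 mol %), CH2Cl2, 0 → 25 °C
Reagents that add atoms: none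
Why: Hydrazone oxidation followed by enantioselective 1,5 C–H insertion of the donor/donor rhodium carbene into the 4-methoxybenzyl ether (the reaction type of step 7) closes furan D1, the catalyst fixing its C-3 as R independently of the remote centres and the concerted insertion giving the cis C-2 epimer.

Step 22
Reactants: 30 C-2(D1) epimer of 31
Product: 31 octa-O-methyl ether of 32 [core (1R,7R,11bR); furan D1 (2R,3R)-trans]
Conditions: TFA, CH2Cl2, 0 → 25 °C
Reagents that add atoms: none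
Why: Acid-mediated epimerisation: the C-2–O bond of furan D1 ionises to a 4-methoxybenzyl cation that recloses to the more stable trans ring, changing only this benzylic ether carbon; any cis isomer of furan D2 left from step 14 would be corrected in the same way.

Step 23
Reactants: 31 octa-O-methyl ether of 32
Product: 32 CNP0154047.1 (target)
Conditions: BBr3, CH2Cl2, −78 → 25 °C; H2O
Reagents that add atoms: none
Why: BBr3 ether cleavage removes all eight aryl methyl groups; the molecule has no stilbene that acid could cyclise, and both dihydrofurans are already in their thermodynamic trans form.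

**Compound list**

1 | 3,5-dihydroxybenzyl alcohol | OCc1cc(O)cc(O)c1 | starting material
2 | 3,5-diisopropoxybenzyl alcohol | CC(C)Oc1cc(CO)cc(OC(C)C)c1 | intermediate
3 | 2-bromo-5-methoxyphenol | COc1ccc(Br)c(O)c1 | starting material
4 | 1-bromo-2-[(3,5-diisopropoxybenzyl)oxy]-4-methoxybenzene | COc1ccc(Br)c(OCc2cc(OC(C)C)cc(OC(C)C)c2)c1 | intermediate
5 | 2-bromo-4,6-dimethoxybenzaldehyde | COc1cc(Br)c(C=O)c(OC)c1 | starting material
6 | {2-[(3,5-diisopropoxybenzyl)oxy]-4-methoxyphenyl}lithium (not isolated) | [Li]c1ccc(OC)cc1OCc1cc(OC(C)C)cc(OC(C)C)c1 | intermediate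
7 | (2-bromo-4,6-dimethoxyphenyl){2-[(3,5-diisopropoxybenzyl)oxy]-4-methoxyphenyl}methanol (racemic) | COc1ccc(C(O)c2c(OC)cc(OC)cc2Br)c(OCc2cc(OC(C)C)cc(OC(C)C)c2)c1 | intermediate
8 | (2-bromo-4,6-dimethoxyphenyl){2-[(3,5-diisopropoxybenzyl)oxy]-4-methoxyphenyl}methanone | COc1ccc(C(=O)c2c(OC)cc(OC)cc2Br)c(OCc2cc(OC(C)C)cc(OC(C)C)c2)c1 | intermediate
9 | hydrazone of ketone 8 (E/Z mixture) | COc1ccc(C(=NN)c2c(OC)cc(OC)cc2Br)c(OCc2cc(OC(C)C)cc(OC(C)C)c2)c1 | intermediate
10 | 1-bromo-2-(diazo{2-[(3,5-diisopropoxybenzyl)oxy]-4-methoxyphenyl}methyl)-3,5-dimethoxybenzene | [N-]=[N+]=C(c1ccc(OC)cc1OCc1cc(OC(C)C)cc(OC(C)C)c1)c1c(OC)cc(OC)cc1Br | intermediate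
11 | (2R,3R)-3-(2-bromo-4,6-dimethoxyphenyl)-2-(3,5-diisopropoxyphenyl)-6-methoxy-2,3-dihydrobenzofuran (2,3-cis) | COc1ccc2c(c1)O[C@@H](c1cc(OC(C)C)cc(OC(C)C)c1)[C@H]2c1c(OC)cc(OC)cc1Br | intermediate
12 | aryllithium of 11, Li in place of Br (not isolated) | COc1ccc2c(c1)O[C@@H](c1cc(OC(C)C)cc(OC(C)C)c1)[C@H]2c1c(OC)cc(OC)cc1[Li] | intermediate
13 | 2-[(2R,3R)-2-(3,5-diisopropoxyphenyl)-6-methoxy-2,3-dihydrobenzofuran-3-yl]-3,5-dimethoxybenzoic acid | COc1ccc2c(c1)O[C@@H](c1cc(OC(C)C)cc(OC(C)C)c1)[C@H]2c1c(OC)cc(OC)cc1C(=O)O | intermediate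
14 | 2-[(1R)-2-(3,5-diisopropoxyphenyl)-1-(2-hydroxy-4-methoxyphenyl)ethyl]-3,5-dimethoxybenzoic acid | CC(C)Oc1cc(C[C@H](c2ccc(OC)cc2O)c2c(OC)cc(OC)cc2C(=O)O)cc(OC(C)C)c1 | intermediate
15 | methyl 2-[(1R)-2-(3,5-diisopropoxyphenyl)-1-(2,4-dimethoxyphenyl)ethyl]-3,5-dimethoxybenzoate (not isolated) | CC(C)Oc1cc(C[C@H](c2ccc(OC)cc2OC)c2c(OC)cc(OC)cc2C(=O)OC)cc(OC(C)C)c1 | intermediate
16 | 2-[(1R)-2-(3,5-diisopropoxyphenyl)-1-(2,4-dimethoxyphenyl)ethyl]-3,5-dimethoxybenzoic acid | CC(C)Oc1cc(C[C@H](c2ccc(OC)cc2OC)c2c(OC)cc(OC)cc2C(=O)O)cc(OC(C)C)c1 | intermediate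
17 | mixed anhydride of 16 with trifluoroacetic acid (not isolated) | CC(C)Oc1cc(C[C@H](c2ccc(OC)cc2OC)c2c(OC)cc(OC)cc2C(=O)OC(=O)C(F)(F)F)cc(OC(C)C)c1 | intermediate
18 | (10R)-10-(2,4-dimethoxyphenyl)-2,4-diisopropoxy-7,9-dimethoxy-10,11-dihydro-5H-dibenzo[a,d][7]annulen-5-one | CC(C)Oc1cc(OC(C)C)c2c(c1)C[C@H](c1ccc(OC)cc1OC)c1c(OC)cc(OC)cc1C2=O | intermediate
19 | (10R)-10-(2,4-dimethoxyphenyl)-4-hydroxy-2-isopropoxy-7,9-dimethoxy-10,11-dihydro-5H-dibenzo[a,d][7]annulen-5-one | CC(C)Oc1cc(O)c2c(c1)C[C@H](c1ccc(OC)cc1OC)c1c(OC)cc(OC)cc1C2=O | intermediate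
20 | (10R)-10-(2,4-dimethoxyphenyl)-2-isopropoxy-7,9-dimethoxy-10,11-dihydro-5H-dibenzo[a,d][7]annulene-4,5-diol (C-5 epimers) | CC(C)Oc1cc(O)c2c(c1)C[C@H](c1ccc(OC)cc1OC)c1c(OC)cc(OC)cc1C2O | intermediate
21 | (10R)-10-(2,4-dimethoxyphenyl)-2-isopropoxy-7,9-dimethoxy-10,11-dihydro-4H-dibenzo[a,d][7]annulen-4-one, the ortho-quinone methide with a C-4a=C-5 double bond (not isolated) | CC(C)OC1=CC(=O)C2=Cc3cc(OC)cc(OC)c3[C@@H](c3ccc(OC)cc3OC)CC2=C1 | intermediate
22 | (1R,7R,11bR)-7-(2,4-dimethoxyphenyl)-4-isopropoxy-8,10-dimethoxy-1-(4-methoxyphenyl)-1,6,7,11b-tetrahydrobenzo[6,7]cyclohepta[1,2,3-cd]benzofuran | CC(C)Oc1cc2c3c(c1)C[C@H](c1ccc(OC)cc1OC)c1c(OC)cc(OC)cc1[C@H]3[C@H](c1ccc(OC)cc1)O2 | intermediate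
23 | (1R,7R,11bR)-7-(2,4-dimethoxyphenyl)-8,10-dimethoxy-1-(4-methoxyphenyl)-1,6,7,11b-tetrahydrobenzo[6,7]cyclohepta[1,2,3-cd]benzofuran-4-ol | Oc1cc2c3c(c1)C[C@H](c1ccc(OC)cc1OC)c1c(OC)cc(OC)cc1[C@H]3[C@H](c1ccc(OC)cc1)O2 | intermediate
24 | (1R,7R,11bR)-7-(2,4-dimethoxyphenyl)-4-hydroxy-8,10-dimethoxy-1-(4-methoxyphenyl)-1,6,7,11b-tetrahydrobenzo[6,7]cyclohepta[1,2,3-cd]benzofuran-5-carbaldehyde | Oc1cc2c3c(c1C=O)C[C@H](c1ccc(OC)cc1OC)c1c(OC)cc(OC)cc1[C@H]3[C@H](c1ccc(OC)cc1)O2 | intermediate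
25 | (1R,7R,11bR)-7-(2,4-dimethoxyphenyl)-8,10-dimethoxy-4-[(4-methoxybenzyl)oxy]-1-(4-methoxyphenyl)-1,6,7,11b-tetrahydrobenzo[6,7]cyclohepta[1,2,3-cd]benzofuran-5-carbaldehyde | COc1ccc(COc2cc3c4c(c2C=O)C[C@H](c2ccc(OC)cc2OC)c2c(OC)cc(OC)cc2[C@H]4[C@H](c2ccc(OC)cc2)O3)cc1 | intermediate
26 | (3,5-dimethoxyphenyl){(1R,7R,11bR)-7-(2,4-dimethoxyphenyl)-8,10-dimethoxy-4-[(4-methoxybenzyl)oxy]-1-(4-methoxyphenyl)-1,6,7,11b-tetrahydrobenzo[6,7]cyclohepta[1,2,3-cd]benzofuran-5-yl}methanol (carbinol epimers) | COc1ccc(COc2cc3c4c(c2C(O)c2cc(OC)cc(OC)c2)C[C@H](c2ccc(OC)cc2OC)c2c(OC)cc(OC)cc2[C@H]4[C@H](c2ccc(OC)cc2)O3)cc1 | intermediate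
27 | (3,5-dimethoxyphenyl){(1R,7R,11bR)-7-(2,4-dimethoxyphenyl)-8,10-dimethoxy-4-[(4-methoxybenzyl)oxy]-1-(4-methoxyphenyl)-1,6,7,11b-tetrahydrobenzo[6,7]cyclohepta[1,2,3-cd]benzofuran-5-yl}methanone | COc1ccc(COc2cc3c4c(c2C(=O)c2cc(OC)cc(OC)c2)C[C@H](c2ccc(OC)cc2OC)c2c(OC)cc(OC)cc2[C@H]4[C@H](c2ccc(OC)cc2)O3)cc1 | intermediate
28 | hydrazone of ketone 27 (E/Z mixture) | COc1ccc(COc2cc3c4c(c2C(=NN)c2cc(OC)cc(OC)c2)C[C@H](c2ccc(OC)cc2OC)c2c(OC)cc(OC)cc2[C@H]4[C@H](c2ccc(OC)cc2)O3)cc1 | intermediate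
29 | diaryldiazomethane from 28, C=N2 in place of C=O of 27 (not isolated) | COc1ccc(COc2cc3c4c(c2C(=[N+]=[N-])c2cc(OC)cc(OC)c2)C[C@H](c2ccc(OC)cc2OC)c2c(OC)cc(OC)cc2[C@H]4[C@H](c2ccc(OC)cc2)O3)cc1 | intermediate
30 | C-2(D1) epimer of 31: core (1R,7R,11bR), furan D1 (2S,3R)-cis | COc1ccc([C@H]2Oc3cc4c5c(c3[C@H]2c2cc(OC)cc(OC)c2)C[C@H](c2ccc(OC)cc2OC)c2c(OC)cc(OC)cc2[C@H]5[C@H](c2ccc(OC)cc2)O4)cc1 | intermediate
31 | octa-O-methyl ether of 32: core (1R,7R,11bR), furan D1 (2R,3R)-trans | COc1ccc([C@@H]2Oc3cc4c5c(c3[C@H]2c2cc(OC)cc(OC)c2)C[C@H](c2ccc(OC)cc2OC)c2c(OC)cc(OC)cc2[C@H]5[C@H](c2ccc(OC)cc2)O4)cc1 | intermediate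
32 | CNP0154047.1: (1R,7R,11bR)-7-(2,4-dihydroxyphenyl)-1-(4-hydroxyphenyl)-1,6,7,11b-tetrahydrobenzo[6,7]cyclohepta[1,2,3-cd]benzofuran-8,10-diol core fused at O-4/C-5 to furan D1, which carries (2R)-2-(4-hydroxyphenyl) and (3R)-3-(3,5-dihydroxyphenyl) groups trans | Oc1ccc([C@@H]2Oc3cc4c5c(c3[C@H]2c2cc(O)cc(O)c2)C[C@H](c2ccc(O)cc2O)c2c(O)cc(O)cc2[C@H]5[C@H](c2ccc(O)cc2)O4)cc1 | target

**Count and risks**

Total step count: 23. Longest linear sequence: 23 steps, from 1 (3 and 5 are purchased).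

Steps most likely to fail:

Step 14. The addition of the ylide to the ortho-quinone methide may show poor or reversed facial selectivity if ring B is not held pseudo-axial, and the sulfonium salt may benzylate the phenoxide before the quinone methide forms. The fallback replaces the ylide annulation by a catalyst-controlled carbene insertion and sets out from 19. Alkylation of the chelated phenol with 4-methoxybenzyl chloride (K2CO3, DMF, 60 °C) should give the 4-[(4-methoxybenzyl)oxy] ether of ketone 19 F1. Hydrazine hydrate (AcOH, EtOH, heat) should convert it into the hydrazone of this cyclic ketone F2, and MnO2 should give the cyclic diaryldiazomethane F3. Rh2(R-PTAD)4 should then insert the carbene into the ether C–H to give the 1,11b-cis isomer of 22 F4, in which C-11b is fixed by the catalyst and not by the conformation of ring E. Treatment with TFA in CH2Cl2 should epimerise C-1 to the trans ring, and the sequence comes back to the route at 22.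

Step 5. The condensation may stall because the carbonyl group is flanked by three ortho substituents and is deactivated by two alkoxy-rich aryl groups, and long heating invites displacement of the ortho bromide by the hydrazone nitrogen. The fallback activates the carbon by thionation and sets out from 8. Lawesson's reagent (toluene, 100 °C) should give the diaryl thioketone F5. Thioketones exchange sulfur for hydrazine far more readily than ketones exchange oxygen, so hydrazine hydrate in EtOH at 25 °C should then give the hydrazone with loss of H2S, and the sequence comes back to the route at 9.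

Step 21. The congested carbene, with two ortho substituents on ring A, may insert into the C-7 methine C–H of ring E (also a 1,5 relationship) or form azine instead of reaching the ether CH2, and the hydrazone needed for it may form only slowly in step 20. The fallback builds furan D1 by ylide annulation and sets out from 24. Addition of excess 3,5-dimethoxyphenylmagnesium bromide to the free salicylaldehyde should give the ortho-hydroxybenzhydrol F6. Treatment with (4-methoxybenzyl)dimethylsulfonium tetrafluoroborate and Cs2CO3 in MeCN should pass through the ring-A ortho-quinone methide F7 to the trans furan D1, and the sequence comes back to the route at 31. In this variant the remote centres are not expected to bias the quinone methide faces strongly, so 31 would have to be separated by chromatography from its diastereomer of opposite D1 configuration.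

Further compounds
F1 | step 14 | (10R)-10-(2,4-dimethoxyphenyl)-2-isopropoxy-7,9-dimethoxy-4-[(4-methoxybenzyl)oxy]-10,11-dihydro-5H-dibenzo[a,d][7]annulen-5-one | CC(C)Oc1cc(OCc2ccc(OC)cc2)c2c(c1)C[C@H](c1ccc(OC)cc1OC)c1c(OC)cc(OC)cc1C2=O
F2 | step 14 | hydrazone of ketone F1 | CC(C)Oc1cc(OCc2ccc(OC)cc2)c2c(c1)C[C@H](c1ccc(OC)cc1OC)c1c(OC)cc(OC)cc1C2=NN
F3 | step 14 | 5-diazo analogue of F1 (cyclic diaryldiazomethane) | CC(C)Oc1cc(OCc2ccc(OC)cc2)c2c(c1)C[C@H](c1ccc(OC)cc1OC)c1c(OC)cc(OC)cc1C2=[N+]=[N-]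
F4 | step 14 | (1S,7R,11bR)-7-(2,4-dimethoxyphenyl)-4-isopropoxy-8,10-dimethoxy-1-(4-methoxyphenyl)-1,6,7,11b-tetrahydrobenzo[6,7]cyclohepta[1,2,3-cd]benzofuran (1,11b-cis isomer of 22) | CC(C)Oc1cc2c3c(c1)C[C@H](c1ccc(OC)cc1OC)c1c(OC)cc(OC)cc1[C@H]3[C@@H](c1ccc(OC)cc1)O2
F5 | step 5 | (2-bromo-4,6-dimethoxyphenyl){2-[(3,5-diisopropoxybenzyl)oxy]-4-methoxyphenyl}methanethione | COc1ccc(C(=S)c2c(OC)cc(OC)cc2Br)c(OCc2cc(OC(C)C)cc(OC(C)C)c2)c1
F6 | step 21 | (1R,7R,11bR)-5-[(3,5-dimethoxyphenyl)(hydroxy)methyl]-7-(2,4-dimethoxyphenyl)-8,10-dimethoxy-1-(4-methoxyphenyl)-1,6,7,11b-tetrahydrobenzo[6,7]cyclohepta[1,2,3-cd]benzofuran-4-ol (carbinol epimers) | Oc1cc2c3c(c1C(O)c1cc(OC)cc(OC)c1)C[C@H](c1ccc(OC)cc1OC)c1c(OC)cc(OC)cc1[C@H]3[C@H](c1ccc(OC)cc1)O2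
F7 | step 21 | ring-A ortho-quinone methide from F6 (C-4 carbonyl; C-5 exocyclic 3,5-dimethoxybenzylidene) | O=C1C=C2O[C@@H](c3ccc(OC)cc3)[C@@H]3c4cc(OC)cc(OC)c4[C@@H](c4ccc(OC)cc4OC)CC(=C23)C1=Cc1cc(OC)cc(OC)c1
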